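**Retrosynthetic overview**
1. Target 12 ⇒ imbricatolic acid 11 + a formyl donor (O15–CHO ester bond, made last).
2. 11 ⇒ isocupressic acid 10 (C13–H by asymmetric hydrogenation) ⇒ tertiary allylic acetate 6 (C15–O bond by 1,3-acetate shift; 8(17)-alkene by dehydration of the 8α-OH).
3. Key disconnection: the C19–O bonds. The 19-oic acid 4 ⇒ sclareol 1 by site-selective oxygenation of the axial C4 methyl, which makes C4 a stereocentre.
4. Ring formation: none. Both rings of the trans-decalin, with C5, C9 and C10, come intact from sclareol.

Assumption: the target is read as the 15-O-formate of imbricatolic acid, (4S,5R,9S,10R,13S)-15-formyloxylabd-8(17)-en-19-oic acid (normal labdane series: 5α-H, 9α-H, 10β-CH3, axial 4β-COOH), and (−)-sclareol, a bulk fragrance feedstock of the same absolute decalin configuration, is taken as the one cheap commercial starting material.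

**Step 1**
Reactants: 1 (−)-sclareol [(13R)-labd-14-ene-8α,13-diol]
Product: 4 (13R)-8α,13-dihydroxylabd-14-en-19-oic acid, via 19-hydroxysclareol 2 (not isolated), via sclareol-19-al 3 (not isolated)
Conditions: engineered cytochrome P450 C19-oxidase (heme-iron monooxygenase–reductase fusion of the CYP102A1 type, E. coli lysate), NADP+ (cat.), glucose dehydrogenase, D-glucose (4 equiv), air (O2), K2HPO4/KH2PO4 buffer pH 8.0, 5% EtOH, 25 °C, 24 h; acid–base extraction
Reagents that add atoms: dioxygen, O=O
Why: Proposed new method: a P450 active site re-shaped by directed evolution from the known sclareol-accepting CYP102A1 variants (which hydroxylate C3), so that sclareol, held by its two tertiary hydroxyls at the channel mouth, sits with the β-face axial C4 methyl closest to the heme; the ferryl-oxo porphyrin radical cation (tetravalent iron) abstracts a methyl hydrogen and hydroxyl rebound gives 2, and two more turnovers on the still-bound alcohol give the gem-diol (aldehyde 3) and then acid 4, positional control overriding the roughly 3 kcal/mol stronger primary C–H bond; because the axial C19 and equatorial C18 methyls are diastereotopic, oxidising only C19 makes C4 a stereocentre (4S) under catalyst control; closest known reaction type: single-P450 three-step methyl-to-carboxylic-acid oxidations (ent-kaurene oxidase at the axial C4 methyl of ent-diterpenes, conifer CYP720B enzymes at C18, CYP71AV1 on amorphadiene) and the ring-A hydroxylations of sclareol by CYP102A1 variants and by fungal cells.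

**Step 2**
Reactants: 4 (13R)-8α,13-dihydroxylabd-14-en-19-oic acid
Product: 6 (13R)-13-acetoxy-8α-hydroxylabd-14-en-19-oic acid, via mixed acetic anhydride 5 (not isolated)
Conditions: Ac2O (3 equiv), Et3N, DMAP (cat.), CH2Cl2, 0 °C to rt; then H2O–THF, rt
Reagents that add atoms: acetic anhydride, CC(=O)OC(C)=O
Why: DMAP-catalysed O-acylation in which the open-chain, linalool-type tertiary 13-OH is acetylated while the ring 8α-OH, shielded by C17, C20 and the C9 side chain, is not; the mixed anhydride formed at the hindered acid is hydrolysed at its acetyl carbonyl in the aqueous hold, and no stereocentre is touched.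

**Step 3**
Reactants: 6 (13R)-13-acetoxy-8α-hydroxylabd-14-en-19-oic acid
Product: 7 (13E)-15-acetoxy-8α-hydroxylabd-13-en-19-oic acid
Conditions: PdCl2(MeCN)2 (5 mol %), THF, rt, 12 h; minor 13Z isomer removed on AgNO3-impregnated silica
Reagents that add atoms: none
Why: Overman-type [3,3] allylic acetate transposition catalysed by divalent palladium (cyclisation-induced rearrangement) moves the acetate from tertiary C13 to primary C15 (new C15–O bond) and gives the trisubstituted alkene, with E favoured (about 4:1 expected) by the chair acetoxonium intermediate carrying the large chain equatorial; the C13 stereocentre is deliberately erased here.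

**Step 4**
Reactants: 7 (13E)-15-acetoxy-8α-hydroxylabd-13-en-19-oic acid
Product: 9 acetylisocupressic acid [(13E)-15-acetoxylabda-8(17),13-dien-19-oic acid], via acid chloride 8 (not isolated)
Conditions: SOCl2 (3 equiv), pyridine, CH2Cl2, −78 °C, 1 h; then H2O–THF–pyridine, DMAP (cat.), 40 °C
Reagents that add atoms: water, O; thionyl chloride, O=S(Cl)Cl (its chlorine stays only in 8)
Why: chlorosulfite formation followed by pyridine-mediated E2 elimination: the 8α leaving group is equatorial, so no ring C–H is antiperiplanar to it and only the C17 methyl hydrogens can be, which gives the exocyclic 8(17)-alkene; the C19 acid is converted to its chloride in passing and is returned by the aqueous pyridine hold.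

**Step 5**
Reactants: 9 acetylisocupressic acid
Product: 10 isocupressic acid [(13E)-15-hydroxylabda-8(17),13-dien-19-oic acid]
Conditions: K2CO3, MeOH, rt, 3 h; 10% citric acid work-up
Reagents that add atoms: none
Why: base-catalysed transesterification (methanolysis) removes the primary allylic acetate, while the hindered axial carboxylate is inert and is re-protonated on work-up.

**Step 6**
Reactants: 10 isocupressic acid
Product: 11 imbricatolic acid [(13S)-15-hydroxylabd-8(17)-en-19-oic acid]
Conditions: Ru(OAc)2[(R)-BINAP] (1 mol %), H2 (100 atm), 95% aq. MeOH, 20 °C, 24 h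
Reagents that add atoms: none
Why: Noyori hydroxyl-directed asymmetric hydrogenation: the alkoxide-bound ruthenium hydride reduces only the allylic-alcohol alkene, and (R)-BINAP on the E isomer delivers hydrogen to the face that gives 13S (the geraniol to (S)-citronellol sense) under catalyst control, while the exocyclic 8(17)-alkene, which has no coordinating group within reach, is left.

**Step 7**
Reactants: 11 imbricatolic acid
Product: 12 (13S)-15-formyloxylabd-8(17)-en-19-oic acid (target)
Conditions: HCO2CH2CF3 (neat, excess), 65 °C, 24 h
Reagents that add atoms: 2,2,2-trifluoroethyl formate, O=COCC(F)(F)F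
Why: O-formylation by acyl transfer from an activated formate ester forms the formate C–O bond at the only unhindered hydroxyl; the neutral conditions leave the exocyclic alkene and the hindered free acid untouched.

**Compound list**
1 | (−)-sclareol, (13R)-labd-14-ene-8α,13-diol | C[C@@]1(O)CC[C@@H]2[C@](C)(CCCC2(C)C)[C@H]1CC[C@@](C)(O)C=C | starting material
2 | 19-hydroxysclareol, (13R)-labd-14-ene-8α,13,19-triol | C[C@@]1(O)CC[C@@H]2[C@](C)(CCC[C@]2(C)CO)[C@H]1CC[C@@](C)(O)C=C | intermediate (not isolated)
3 | sclareol-19-al, (13R)-8α,13-dihydroxylabd-14-en-19-al | C[C@@]1(O)CC[C@@H]2[C@](C)(CCC[C@]2(C)C=O)[C@H]1CC[C@@](C)(O)C=C | intermediate (not isolated)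
4 | (13R)-8α,13-dihydroxylabd-14-en-19-oic acid | C[C@@]1(O)CC[C@@H]2[C@](C)(CCC[C@]2(C)C(=O)O)[C@H]1CC[C@@](C)(O)C=C | intermediate
5 | mixed acetic anhydride of 6, (13R)-13-acetoxy-8α-hydroxylabd-14-en-19-oic acetic anhydride | C[C@@]1(O)CC[C@@H]2[C@](C)(CCC[C@]2(C)C(=O)OC(C)=O)[C@H]1CC[C@@](C)(OC(C)=O)C=C | intermediate (not isolated)
6 | (13R)-13-acetoxy-8α-hydroxylabd-14-en-19-oic acid | C[C@@]1(O)CC[C@@H]2[C@](C)(CCC[C@]2(C)C(=O)O)[C@H]1CC[C@@](C)(OC(C)=O)C=C | intermediate
7 | (13E)-15-acetoxy-8α-hydroxylabd-13-en-19-oic acid | C[C@@]1(O)CC[C@@H]2[C@](C)(CCC[C@]2(C)C(=O)O)[C@H]1CC/C(C)=C/COC(C)=O | intermediate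
8 | acid chloride of 9, (13E)-15-acetoxylabda-8(17),13-dien-19-oyl chloride | C=C1CC[C@@H]2[C@](C)(CCC[C@]2(C)C(Cl)=O)[C@H]1CC/C(C)=C/COC(C)=O | intermediate (not isolated)
9 | acetylisocupressic acid, (13E)-15-acetoxylabda-8(17),13-dien-19-oic acid | C=C1CC[C@@H]2[C@](C)(CCC[C@]2(C)C(=O)O)[C@H]1CC/C(C)=C/COC(C)=O | intermediate
10 | isocupressic acid, (13E)-15-hydroxylabda-8(17),13-dien-19-oic acid | C=C1CC[C@@H]2[C@](C)(CCC[C@]2(C)C(=O)O)[C@H]1CC/C(C)=C/CO | intermediate
11 | imbricatolic acid, (13S)-15-hydroxylabd-8(17)-en-19-oic acid | C=C1CC[C@@H]2[C@](C)(CCC[C@]2(C)C(=O)O)[C@H]1CC[C@H](C)CCO | intermediate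
12 | (13S)-15-formyloxylabd-8(17)-en-19-oic acid | C=C1CC[C@@H]2[C@](C)(CCC[C@]2(C)C(=O)O)[C@H]1CC[C@H](C)CCOC=O | target

**Totals and risks**
Total steps: 7. Longest linear sequence: 7 (1 to 12). No carbon–carbon bond is made.

The three steps most likely to fail are 1, 4 and 6.

Step 1 (the proposed enzyme). Selectivity for C19 over C3, C2 and C18, and the depth of oxidation, are unproven. The fallback sets out from 1 and comes back at 4 with known chemistry. Whole-cell hydroxylation of 1 with a wild-type Cunninghamella strain is a documented biotransformation that gives ring-A alcohols of sclareol, the 18- and 19-ols among them; the 19-ol is a minor product. 19-Hydroxysclareol 2 is isolated by chromatography. TEMPO/PhI(OAc)2 in CH2Cl2 then oxidises the neopentyl primary alcohol, leaving the tertiary alcohols untouched, to sclareol-19-al 3. Pinnick oxidation (NaClO2, NaH2PO4, 2-methyl-2-butene, tBuOH–H2O) gives 4. New compounds on this way: none F0.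

Step 4 (dehydration). The exo/endo ratio may be poor, or the free acid and allylic acetate may not tolerate SOCl2. The fallback sets out from 7 and comes back at 9, replacing electrophilic activation by a reagent-free thermal syn-elimination of an ester. The 8α-OH is acetylated under forcing conditions (AcCl, N,N-dimethylaniline, CH2Cl2, 40 °C). The product is held for a time as (13E)-8α,15-diacetoxylabd-13-en-19-oic acetic anhydride F1 and is released by aqueous pyridine as (13E)-8α,15-diacetoxylabd-13-en-19-oic acid F2. Heating F2 in 2,4,6-collidine at 170 °C expels the tertiary acetate as acetic acid and gives 9. A lower exo/endo ratio is expected here than from the E2 route; the endocyclic isomers are removed on AgNO3-impregnated silica.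

Step 6 (asymmetric hydrogenation). It needs geometrically pure 13E material, since the 13Z isomer gives 13R, and it must spare the exocyclic alkene. The fallback sets out from 10, which may be an E/Z mixture, and comes back at 11 with a metal-free, E/Z-convergent reduction. MnO2 in CH2Cl2 oxidises the allylic alcohol to (13E)-15-oxolabda-8(17),13-dien-19-oic acid F3. Organocatalytic transfer hydrogenation follows: 2-tert-butyl-3-methylimidazolidin-4-one trichloroacetate (20 mol %), Hantzsch ester, CHCl3, −30 °C, using the catalyst enantiomer that turns citral into (S)-citronellal. Both enal isomers converge through iminium isomerisation on (13S)-15-oxolabd-8(17)-en-19-oic acid F4. NaBH4 in MeOH at 0 °C gives 11.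

**Further compounds**
F0 | step 1 | none | none
F1 | step 4 | (13E)-8α,15-diacetoxylabd-13-en-19-oic acetic anhydride | C[C@@]1(OC(C)=O)CC[C@@H]2[C@](C)(CCC[C@]2(C)C(=O)OC(C)=O)[C@H]1CC/C(C)=C/COC(C)=O
F2 | step 4 | (13E)-8α,15-diacetoxylabd-13-en-19-oic acid | C[C@@]1(OC(C)=O)CC[C@@H]2[C@](C)(CCC[C@]2(C)C(=O)O)[C@H]1CC/C(C)=C/COC(C)=O
F3 | step 6 | (13E)-15-oxolabda-8(17),13-dien-19-oic acid | C=C1CC[C@@H]2[C@](C)(CCC[C@]2(C)C(=O)O)[C@H]1CC/C(C)=C/C=O
F4 | step 6 | (13S)-15-oxolabd-8(17)-en-19-oic acid | C=C1CC[C@@H]2[C@](C)(CCC[C@]2(C)C(=O)O)[C@H]1CC[C@H](C)CC=O
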